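Count the charge. You are asked about a flask already followed up to the moment of decision, and a cooler run stands beside it.

| setting | north-west | west | flask |
|---|---|---|---|
| starting material | 0.011 M | 0.011 M | 0.011 M |
| first nucleophile | 8.8 mM | 8.8 mM | 8.80 mM |
| second nucleophile | 0.0165 M | 0.0165 M | 0.0165 M |
| protic impurity | 0.22 mM | 0.22 mM | 0.220 mM |
| temperature | 50 °C | 45 °C | 50 °C |
| remark | the very flask that is asked about, followed so far | run made earlier |  |
| time |  |  | 5.0 min |

| run | time / min | target / % | starting material / % |
|---|---|---|---|
| north-west | 0.667 | 16.6 | 48.4 |
| north-west | 2.00 | 37.1 | 11.8 |
| north-west | 3.00 | 41.2 | 5.0 |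
| north-west | 5.00 | 43.3 | 1.3 |
| west | 0.667 | 9.8 | 65.6 |
| west | 2.00 | 27.4 | 28.8 |
| west | 3.00 | 35.2 | 15.3 |
| west | 5.00 | 41.2 | 5.1 |

(standard deviation of a reading: 0.5 percentage points)

- target that was removed still counts
- the numbers in the tables scatter by 0.5 percentage points (one standard deviation)
- on the list of suspects stand: starting material -> intermediate; first nucleophile + intermediate -> target; second nucleophile + intermediate -> other capture product; starting material + protic impurity -> quenched substrate; starting material <-> dormant form
- additions bring no volume worth counting

- zeta: change nothing and wait 2.5 min more
- delta: at 5.0 min raise the temperature by 25 K, then wait 2.5 min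
- theta: at 5.0 min add second nucleophile, 100% of the amount charged, then wait 2.5 min
- epsilon: at 5.0 min take out 90% of the target then present, then wait 2.5 min

- target, in percent of the starting material first charged, at 5.0 min
- the option that brings most further target ("none" if no option brings more than 2 percentage points) (zeta / delta / theta / epsilon / none)
- target present, with what was taken out counted in, in percent of the starting material first charged, after zeta
- target present, with what was taken out counted in, in percent of the starting material first charged, after delta

Open the ledger on the north-west run at 5.00 min. It shows 43.3% of the charge as target and 1.3% as starting material. The protic impurity, taken one for one, can claim at most 2.00%. If everything else passed the fork between the nucleophiles, each point of starting material lost gave 0.448 of a point of target. But from 2.00 min to 5.00 min target rose 6.2 percentage points while starting material fell from 11.8% to 1.3%, a late return of 0.590, more than that whole-run figure. Yet by then 54.1% of the first nucleophile has gone into target. Some of the late rise may be intermediate emptying, so this is a rough reading.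

Take it at face value, and the target on the books needs 73.3% of the charge through the fork. That leaves 23.4%: call it the parked entry, charge that on this reckoning has not reached the fork. If heating brings it back at the same return, it is worth 14 points. Waiting looks poorer than that: target rose 2.1 points over the last stretch of the run. On that assumption about heating, this reckoning commits to delta.

The forecast parts from this on the best option: it gives 43.4% now, 44.4% after zeta, 44.8% after delta, and best none, on the grounds that “So at most about 1.4 points of target remain.”

The flask gives 43.6% now, 44.6% after zeta and 58.3% after delta, and the best option is delta. Delta adds 15 points, zeta 1 point, theta 0.71 points and epsilon 1 point.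

    starting material → intermediate (k = 0.0120 s⁻¹, Ea = 97.0 kJ mol⁻¹)
    first nucleophile + intermediate → target (k = 6.40 L mol⁻¹ s⁻¹, Ea = 36.0 kJ mol⁻¹)
    second nucleophile + intermediate → other capture product (k = 1.30 L mol⁻¹ s⁻¹, Ea = 48.0 kJ mol⁻¹)
    starting material + protic impurity → quenched substrate (k = 16.0 L mol⁻¹ s⁻¹, Ea = 45.0 kJ mol⁻¹)
    starting material ⇌ dormant form (K = 14.0, k = 0.00620 s⁻¹, Ea = 95.0 kJ mol⁻¹, ΔH = −86.0 kJ mol⁻¹)
    (constants at 50 °C)

In the flask at 0.654 min, starting material has a half-life of 1.9 min by the forward step into dormant form alone, against 0.963 min by the step into intermediate alone, and at 5.00 min dormant form holds 30.7% beside 43.6% of target, while the 14 points reckoned for the parked entry stands against the 15 points that delta added. In the neighbour flask charged with 0.028 M of second nucleophile, dormant form stands at 30.7% at 5.00 min, the same as in the asked flask, with target at 36.4% and other capture product at 29.5%, so the parked entry of 23.4%, carried over from the asked flask at this neighbour's share of target among the two capture products, comes to an estimated 13 points.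

The earlier runs and the new flask were computed on assumed constants; noise was put on by code.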